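The forecaster and a colleague argue over this flask.

- winter: J 2 M (fed, over 2.5 h); D 5 mol%; G 26 mM; the very flask that is asked about, followed so far; the fed solution adds 0.25 times the starting volume
- flask: J 2.0 M (fed, over 2.5 h); D 5 mol%; G 26 mM; time 6.0 d; the fed solution adds 0.25 times the starting volume

- winter (time / d: X / %, J / %): 0.833: 27.9, 72.9; 1.67: 66.9, 33.4; 2.50: 87.1, 12.8; 3.00: 92.8, 7.0

(readings scatter by 0.3 percentage points)

- amounts are per litre of the starting volume; all of the dose is in the solution fed
- the average divides the monomer in chains by the number of chains begun, living and dead together
- the analysis behind the earlier runs scatters by 0.3 percentage points, standard deviation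
- the earlier runs do not show the number of chains; that part of a forecast is a guess

- average number of monomer units in a chain (chains begun, living or dead) at 6.0 d
- part of the J that has reacted at 6.0 d

They do not quarrel over J, which the winter run reads at 7.0% at 3.00 d, still falling. The readings show no chains, so the quarrel is about the count of chains.

The forecaster holds that each D begins a chain. The forecast reads 20 units and 99.7% reacted: “One chain per D gives dp of about 20.”

The colleague reckons otherwise and takes G as a fast trap that removes D one for one before chains matter. G's charge is 26.0% of D's, so it is less than D's, and G is the limiting reagent of that side step. The colleague's quantity is the free share, the part of the D charge that G leaves: 74.0%. One chain per free D gives 27.0 units, and more if some free D still stands when J is gone.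

The flask gives 52.5 units, longer than both numbers, and 99.8% reacted, beside the forecast's 99.7%.

    J + D → L + X (k = 2.20 × 10⁻⁴ M⁻¹ min⁻¹)
    J + L → X + L, rate k2*[L]*[J] (k = 0.0280 M⁻¹ min⁻¹)
    D + G → E (k = 4.60 M⁻¹ min⁻¹)
    D → Z (k = 5.50 × 10⁻⁷ min⁻¹)

In this flask G is at 0% by 0.104 d. Of the free share 74.0%, D still holds 36% at 6.00 d and Z holds 0.198%, so 38.0% of the D charge began chains. At 6.00 d the half-life of J is 0.56 d by growth on L, the propagation, against 76 d by beginning a chain. The second is long against 6.0 d, and J is down to 0.18%, less than the 36% of D, each of its own charge. The neighbour with 0.10 M of G, as much as the D charge, has a reckoned free share of 0%; at 6.0 d it holds D at 0% and G at 0.26%, and it reaches 4.62% reacted, with chains of 358 units.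

Readings and results stem from a simulated flask with constants of no real substance.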